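**Plan**

1. Retrosynthesis: after the phenol ester is removed, ring A of the dihydrobenzofuran is cut at C3a–C7a and C4–C5 (CO2 restored across C7a/C5), then the pyrone C3–O ether bond is cut, then C2–C3 of the side chain.
2. Enabling feature: ring A (C3a, C4, C5, C6, C7, C7a) carries O1 on C7a, OMe on C7, H on C6 and propenyl on C5, which is C3–C6 of a 3-alkoxy-4-methoxy-6-propenyl-2-pyrone; C3a and C4 are the two carbons of a terminal alkyne held to that pyrone by the O1–C2–C3 tether.
3. Forward: an anti alkynol (from pivaloyl-syringaldehyde and (R)-but-3-yn-2-ol) and a 3-diazopyran-2,4-dione (from a dioxinone and crotonyl chloride) are joined by Rh-catalysed O–H insertion; O-methylation then gives the pyrone–alkyne.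
4. One thermal operation closes the dihydrofuran ring and creates the benzene ring (Diels–Alder, then loss of CO2); ester cleavage ends the route.
5. Stereochemistry: C3 (S) comes from (R)-but-3-yn-2-ol by chirality transfer through an allenylindium (net inversion); C2 (S) comes from the anti-selective closed transition state of the same addition; neither centre is touched later, since the ether is made without breaking a bond at C2.
6. The phenol is carried as a pivalate, not a silyl ether: the ring is then a poorer donor, so the benzylic C2–O bond should resist ionisation beside the acidic hydroxypyrone and at the cycloaddition temperature.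

Key step: step 9

Remark: the two bridgehead carbons of cycloadduct 16 form as a mixture and are left undefined in its SMILES, because both become sp2 on CO2 loss; the allene axis of 5 is written in extended-tetrahedral SMILES notation.

**Route**

Step 1
Reactants: 1 syringaldehyde
Product: 2 4-formyl-2,6-dimethoxyphenyl pivalate
Conditions: PivCl, Et3N, DMAP (cat.), CH2Cl2, 0 °C to rt
Reagents that add atoms: pivaloyl chloride, CC(C)(C)C(Cl)=O
Why: DMAP-catalysed O-acylation of the phenol proceeds beside the aldehyde, and the hindered, electron-withdrawing pivalate resists acyl transfer and deactivates the later benzylic ether.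

Step 2
Reactants: 3 (R)-but-3-yn-2-ol
Product: 4 (R)-but-3-yn-2-yl methanesulfonate
Conditions: MsCl, Et3N, CH2Cl2, −78 to 0 °C, used crude
Reagents that add atoms: methanesulfonyl chloride, CS(Cl)(=O)=O
Why: mesylation occurs at oxygen without breaking the C–O bond, so the R configuration is kept.

Step 3
Reactants: 2 4-formyl-2,6-dimethoxyphenyl pivalate; 4 (R)-but-3-yn-2-yl methanesulfonate
Product: 6 4-[(1S,2S)-1-hydroxy-2-methylbut-3-yn-1-yl]-2,6-dimethoxyphenyl pivalate, via (P)-buta-1,2-dienylindium(III) iodide mesylate 5 (not isolated)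
Conditions: Pd(dppf)Cl2 (5 mol %), InI (1.4 equiv), THF–HMPA 3:1, rt
Reagents that add atoms: indium(I) iodide, [In]I (its atoms stay in intermediate 5 only)
Why: in this Marshall propargylation Pd(0) displaces the mesylate anti (SN2') and InI converts the allenylpalladium into allenylindium 5, which adds to the aldehyde through a closed SE2' transition state, so net inversion at the propargylic carbon sets the methyl-bearing centre as S and the aryl group lying away from the allenyl methyl gives the anti (1S,2S) alcohol.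

Step 4
Reactants: 7 2,2,6-trimethyl-4H-1,3-dioxin-4-one; 8 (E)-but-2-enoyl chloride
Product: 10 2,2-dimethyl-6-[(E)-2-oxopent-3-en-1-yl]-4H-1,3-dioxin-4-one, via lithium dienolate of the dioxinone 9 (not isolated)
Conditions: LiHMDS (2.2 equiv), 7 (2.2 equiv), THF, −78 °C; then 8 (1.0 equiv), −78 °C; AcOH quench
Reagents that add atoms: lithium bis(trimethylsilyl)amide, [Li]N([Si](C)(C)C)[Si](C)(C)C (Li stays in intermediate 9 only)
Why: this is a vinylogous Claisen-type C-acylation in which dienolate 9 attacks the acid chloride through its γ-carbon, a second equivalent of 9 takes up the acidic proton of the product, and the E-alkene of 8 is carried over unchanged.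

Step 5
Reactants: 10 2,2-dimethyl-6-[(E)-2-oxopent-3-en-1-yl]-4H-1,3-dioxin-4-one
Product: 12 4-hydroxy-6-[(E)-prop-1-en-1-yl]-2H-pyran-2-one, via acylketene 11 (not isolated)
Conditions: PhMe (dilute), 110 °C
Reagents that add atoms: none
Why: thermal retro-[4+2] of the dioxinone releases acetone and acylketene 11, which the enol oxygen of the distal ketone traps to give the 4-hydroxy-2-pyrone (acylketene lactonisation).

Step 6
Reactants: 12 4-hydroxy-6-[(E)-prop-1-en-1-yl]-2H-pyran-2-one
Product: 13 3-diazo-6-[(E)-prop-1-en-1-yl]-2H-pyran-2,4(3H)-dione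
Conditions: p-ABSA, Et3N, MeCN, 0 °C to rt
Reagents that add atoms: 4-acetamidobenzenesulfonyl azide, CC(=O)Nc1ccc(cc1)S(=O)(=O)N=[N+]=[N-]
Why: Regitz diazo transfer takes place at C3, the only carbon flanked by both carbonyl groups of this cyclic 1,3-dicarbonyl equivalent.

Step 7
Reactants: 6 4-[(1S,2S)-1-hydroxy-2-methylbut-3-yn-1-yl]-2,6-dimethoxyphenyl pivalate; 13 3-diazo-6-[(E)-prop-1-en-1-yl]-2H-pyran-2,4(3H)-dione
Product: 14 4-[(1S,2S)-1-({4-hydroxy-2-oxo-6-[(E)-prop-1-en-1-yl]-2H-pyran-3-yl}oxy)-2-methylbut-3-yn-1-yl]-2,6-dimethoxyphenyl pivalate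
Conditions: Rh2(OAc)4 (2 mol %), PhH, 70 °C, slow addition of 13 (1.3 equiv); crude product taken on directly
Reagents that add atoms: none
Why: in this rhodium-carbenoid O–H insertion the alcohol oxygen captures the electrophilic carbenoid from 13 and proton transfer with enolisation gives the 3-alkoxy-4-hydroxypyrone, no bond to either stereocentre being broken and O–H capture being faster than addition to the alkyne or alkene.

Step 8
Reactants: 14 4-[(1S,2S)-1-({4-hydroxy-2-oxo-6-[(E)-prop-1-en-1-yl]-2H-pyran-3-yl}oxy)-2-methylbut-3-yn-1-yl]-2,6-dimethoxyphenyl pivalate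
Product: 15 4-[(1S,2S)-1-({4-methoxy-2-oxo-6-[(E)-prop-1-en-1-yl]-2H-pyran-3-yl}oxy)-2-methylbut-3-yn-1-yl]-2,6-dimethoxyphenyl pivalate
Conditions: Me2SO4, K2CO3, acetone, rt
Reagents that add atoms: dimethyl sulfate, COS(=O)(=O)OC
Why: O-methylation of the pyronate with dimethyl sulfate and carbonate is the standard route from 4-hydroxy-2-pyrones to 4-methoxy-2-pyrones, and these mild conditions leave the alkyne C–H, the pivalate and both stereocentres alone.

Step 9
Reactants: 15 4-[(1S,2S)-1-({4-methoxy-2-oxo-6-[(E)-prop-1-en-1-yl]-2H-pyran-3-yl}oxy)-2-methylbut-3-yn-1-yl]-2,6-dimethoxyphenyl pivalate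
Product: 17 4-[(2S,3S)-7-methoxy-3-methyl-5-[(E)-prop-1-en-1-yl]-2,3-dihydro-1-benzofuran-2-yl]-2,6-dimethoxyphenyl pivalate (odoratisol A pivalate), via CO2-bridged cycloadduct 16 (not isolated)
Conditions: PhMe (ca. 5 mM), BHT (10 mol %), sealed tube, ca. 170 °C
Reagents that add atoms: none
Why: On heating, the tethered terminal alkyne adds across C3 and C6 of the pyrone diene in a concerted intramolecular [4+2] cycloaddition, forming C3a–C7a (internal alkyne carbon to pyrone C3) and C4–C5 (terminal alkyne carbon to pyrone C6) to give the 2-oxabicyclo[2.2.2]octadienone 16, which loses CO2 by retro-[4+2] and aromatises. The closest known reaction type is the thermal intramolecular 2-pyrone–alkyne Diels–Alder/CO2-extrusion benzannulation, together with the analogous azadiene–alkyne cascades through an O–C–C tether that give dihydrofuro-fused arenes. The dihydrofuran ring closes as the five-membered ring defined by the three-atom tether (O1–C2–C3 joining C7a to C3a) at the moment of cycloaddition, and the benzene ring closes as the six-membered ring of the [4+2] and becomes aromatic when the lactone bridge leaves. No stereocentre is created: C2 and C3 lie on the tether, take no part in the bond reorganisation and keep the trans (2S,3S) arrangement, while the bridgehead centres of 16 disappear. Regiochemistry is fixed by the tether, which can deliver the internal alkyne carbon only to pyrone C3, and periselectivity is secured because the propenyl alkene cannot be reached intramolecularly while high dilution and BHT suppress bimolecular cycloaddition or polymerisation. The 4-pivaloyloxy group keeps the benzylic C2–O bond from ionising at the temperature needed.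

Step 10
Reactants: 17 odoratisol A pivalate
Product: 18 odoratisol A, 4-[(2S,3S)-7-methoxy-3-methyl-5-[(E)-prop-1-en-1-yl]-2,3-dihydro-1-benzofuran-2-yl]-2,6-dimethoxyphenol
Conditions: DIBAL-H (3 equiv), CH2Cl2, −78 °C; aq. Rochelle salt
Reagents that add atoms: none
Why: reductive cleavage of the aryl ester by hydride at low temperature frees the phenol without a phenoxide in protic medium, so the C2 benzylic ether cannot open through a quinone methide and both stereocentres stay as set.

**Compound list**

1 | syringaldehyde (4-hydroxy-3,5-dimethoxybenzaldehyde) | COc1cc(C=O)cc(OC)c1O | starting material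
2 | 4-formyl-2,6-dimethoxyphenyl pivalate | COc1cc(C=O)cc(OC)c1OC(=O)C(C)(C)C | intermediate
3 | (R)-but-3-yn-2-ol | C#C[C@@H](C)O | starting material
4 | (R)-but-3-yn-2-yl methanesulfonate | C#C[C@@H](C)OS(C)(=O)=O | intermediate
5 | (P)-buta-1,2-dienylindium(III) iodide mesylate (formed in situ) | [H]C(C)=[C@]=C([H])[In](I)OS(C)(=O)=O | intermediate
6 | 4-[(1S,2S)-1-hydroxy-2-methylbut-3-yn-1-yl]-2,6-dimethoxyphenyl pivalate | C#C[C@H](C)[C@H](O)c1cc(OC)c(OC(=O)C(C)(C)C)c(OC)c1 | intermediate
7 | 2,2,6-trimethyl-4H-1,3-dioxin-4-one | CC1=CC(=O)OC(C)(C)O1 | starting material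
8 | (E)-but-2-enoyl chloride (crotonyl chloride) | C/C=C/C(Cl)=O | starting material
9 | lithium 2,2-dimethyl-6-methylidene-6H-1,3-dioxin-4-olate (lithium dienolate of 7, formed in situ) | C=C1C=C(O[Li])OC(C)(C)O1 | intermediate
10 | 2,2-dimethyl-6-[(E)-2-oxopent-3-en-1-yl]-4H-1,3-dioxin-4-one | C/C=C/C(=O)CC1=CC(=O)OC(C)(C)O1 | intermediate
11 | (6E)-octa-1,6-diene-1,3,5-trione (acylketene, formed in situ) | C/C=C/C(=O)CC(=O)C=C=O | intermediate
12 | 4-hydroxy-6-[(E)-prop-1-en-1-yl]-2H-pyran-2-one | C/C=C/C1=CC(O)=CC(=O)O1 | intermediate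
13 | 3-diazo-6-[(E)-prop-1-en-1-yl]-2H-pyran-2,4(3H)-dione | C/C=C/C1=CC(=O)C(=[N+]=[N-])C(=O)O1 | intermediate
14 | 4-[(1S,2S)-1-({4-hydroxy-2-oxo-6-[(E)-prop-1-en-1-yl]-2H-pyran-3-yl}oxy)-2-methylbut-3-yn-1-yl]-2,6-dimethoxyphenyl pivalate | C#C[C@H](C)[C@@H](c1cc(OC)c(OC(=O)C(C)(C)C)c(OC)c1)OC1=C(O)C=C(/C=C/C)OC1=O | intermediate
15 | 4-[(1S,2S)-1-({4-methoxy-2-oxo-6-[(E)-prop-1-en-1-yl]-2H-pyran-3-yl}oxy)-2-methylbut-3-yn-1-yl]-2,6-dimethoxyphenyl pivalate | C#C[C@H](C)[C@@H](c1cc(OC)c(OC(=O)C(C)(C)C)c(OC)c1)OC1=C(OC)C=C(/C=C/C)OC1=O | intermediate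
16 | CO2-bridged cycloadduct (2-oxabicyclo[2.2.2]octa-5,7-dien-3-one fused to the dihydrofuran; bridgeheads undefined, formed in situ) | C/C=C/C12OC(=O)C3(O[C@H](c4cc(OC)c(OC(=O)C(C)(C)C)c(OC)c4)[C@@H](C)C3=C1)C(OC)=C2 | intermediate
17 | 4-[(2S,3S)-7-methoxy-3-methyl-5-[(E)-prop-1-en-1-yl]-2,3-dihydro-1-benzofuran-2-yl]-2,6-dimethoxyphenyl pivalate (odoratisol A pivalate) | C/C=C/c1cc(OC)c2c(c1)[C@H](C)[C@@H](c1cc(OC)c(OC(=O)C(C)(C)C)c(OC)c1)O2 | intermediate
18 | odoratisol A | C/C=C/c1cc(OC)c2c(c1)[C@H](C)[C@@H](c1cc(OC)c(O)c(OC)c1)O2 | target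

**Step count**

Total steps: 10. Longest linear sequence: 7 steps (steps 4 to 10, from 7 and 8); the alkynol branch (steps 1 to 3) joins at step 7.

**Steps most likely to fail**

Step 9. The terminal alkyne may add too slowly to the donor-substituted pyrone, so that thermal breakdown (cleavage or elimination at the benzylic C–O bond, or oligomerisation through the propenyl-pyrone triene) overtakes the cycloaddition. The fallback changes the oxidation level of the 2π partner; it sets out from 15 and returns at 17. Lindlar semi-hydrogenation of the terminal alkyne (H2, Pd/CaCO3–Pb, quinoline, EtOAc, rt) should give the vinyl-tethered pyrone F1. Heating in toluene in a sealed tube should effect the intramolecular pyrone–alkene Diels–Alder reaction to the alkene-derived bridged lactone F2 (not isolated), which on loss of CO2 gives the 3a,4-dihydrobenzofuran diene F3 as a mixture at C3a. Dehydrogenation with DDQ (PhH, 0 °C) should then give 17.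

Step 7. The carbenoid may be diverted before the hindered secondary alcohol captures it, by addition to the terminal alkyne to form a furan, by dimerisation, or by insertion into the acidic enol O–H of the product. The fallback replaces carbene insertion by cross-coupling; it sets out from aldehyde 2 and hydroxypyrone 12 and returns at 15. Because a terminal alkyne would itself couple under palladium, the alkyne is carried C-silylated. Commercial (R)-4-(trimethylsilyl)but-3-yn-2-ol is mesylated (MsCl, Et3N) to (R)-4-(trimethylsilyl)but-3-yn-2-yl methanesulfonate F4. Under the conditions of step 3 this should form the silylated allenylindium F5 in situ and add to 2 to give the silyl alkynol F6. Pyrone 12 is brominated at C3 (NBS, CH2Cl2, 0 °C) to 3-bromo-4-hydroxy-6-[(E)-prop-1-en-1-yl]-2H-pyran-2-one F7 and O-methylated (Me2SO4, K2CO3, acetone) to 3-bromo-4-methoxy-6-[(E)-prop-1-en-1-yl]-2H-pyran-2-one F8. Palladium-catalysed C–O coupling of F6 with F8 (t-BuBrettPhos-Pd precatalyst, Cs2CO3, toluene, 90 °C) should give the silylated pyrone ether F9. Buffered fluoride (TBAF, AcOH, THF, 0 °C) then removes the alkynyl silyl group to give 15.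

Step 4. The acylation may be eroded by O-acylation, multiple acylation, or ketene formation from the enolisable acid chloride. The fallback replaces it by aldol addition and oxidation; it sets out from 7 and returns at 10. Enolisation and silylation of 7 (LDA, TMSCl, THF, −78 °C) gives the silyl dienol ether F10. A vinylogous Mukaiyama aldol addition to (E)-crotonaldehyde (BF3·OEt2, CH2Cl2, −78 °C) should give the racemic allylic alcohol F11, and Dess–Martin oxidation should then give 10.

**Further compounds**

F1 | step 9 | 4-[(1S,2S)-1-({4-methoxy-2-oxo-6-[(E)-prop-1-en-1-yl]-2H-pyran-3-yl}oxy)-2-methylbut-3-en-1-yl]-2,6-dimethoxyphenyl pivalate | C=C[C@H](C)[C@@H](c1cc(OC)c(OC(=O)C(C)(C)C)c(OC)c1)OC1=C(OC)C=C(/C=C/C)OC1=O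
F2 | step 9 | alkene-derived CO2-bridged cycloadduct (2-oxabicyclo[2.2.2]oct-5-en-3-one fused to the tetrahydrofuran; new ring centres undefined, not isolated) | C/C=C/C12OC(=O)C3(O[C@H](c4cc(OC)c(OC(=O)C(C)(C)C)c(OC)c4)[C@@H](C)C3C1)C(OC)=C2
F3 | step 9 | 4-[(2S,3S)-7-methoxy-3-methyl-5-[(E)-prop-1-en-1-yl]-2,3,3a,4-tetrahydro-1-benzofuran-2-yl]-2,6-dimethoxyphenyl pivalate (C3a undefined) | C/C=C/C1=CC(OC)=C2O[C@H](c3cc(OC)c(OC(=O)C(C)(C)C)c(OC)c3)[C@@H](C)C2C1
F4 | step 7 | (R)-4-(trimethylsilyl)but-3-yn-2-yl methanesulfonate | C[Si](C)(C)C#C[C@@H](C)OS(C)(=O)=O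
F5 | step 7 | (P)-1-(trimethylsilyl)buta-1,2-dienylindium(III) iodide mesylate (formed in situ) | [H]C(C)=[C@]=C([Si](C)(C)C)[In](I)OS(C)(=O)=O
F6 | step 7 | 4-[(1S,2S)-1-hydroxy-2-methyl-4-(trimethylsilyl)but-3-yn-1-yl]-2,6-dimethoxyphenyl pivalate | C[Si](C)(C)C#C[C@H](C)[C@H](O)c1cc(OC)c(OC(=O)C(C)(C)C)c(OC)c1
F7 | step 7 | 3-bromo-4-hydroxy-6-[(E)-prop-1-en-1-yl]-2H-pyran-2-one | C/C=C/C1=CC(O)=C(Br)C(=O)O1
F8 | step 7 | 3-bromo-4-methoxy-6-[(E)-prop-1-en-1-yl]-2H-pyran-2-one | C/C=C/C1=CC(OC)=C(Br)C(=O)O1
F9 | step 7 | 4-[(1S,2S)-1-({4-methoxy-2-oxo-6-[(E)-prop-1-en-1-yl]-2H-pyran-3-yl}oxy)-2-methyl-4-(trimethylsilyl)but-3-yn-1-yl]-2,6-dimethoxyphenyl pivalate | C[Si](C)(C)C#C[C@H](C)[C@@H](c1cc(OC)c(OC(=O)C(C)(C)C)c(OC)c1)OC1=C(OC)C=C(/C=C/C)OC1=O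
F10 | step 4 | [(2,2-dimethyl-6-methylidene-6H-1,3-dioxin-4-yl)oxy]trimethylsilane | C=C1C=C(O[Si](C)(C)C)OC(C)(C)O1
F11 | step 4 | rac-6-[(E)-2-hydroxypent-3-en-1-yl]-2,2-dimethyl-4H-1,3-dioxin-4-one | C/C=C/C(O)CC1=CC(=O)OC(C)(C)O1
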